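The pyran ring C of the flavan unit is opened at O1–C2 and C4–C4a. That leaves a ketal-protected pyrogallol, used as an O,C-dinucleophile (O1 and the ortho carbon C4a, which lies para to O7 of ring A), and a three-carbon dielectrophile whose ends C2 and C4 are both benzylic and flank carbinol C3. The precursor is an anti, trans-epoxy alcohol: hydroxyl on C2, oxirane across C3–C4, the complete benzylated flavonol already on C4. In one flask a Mitsunobu etherification inverts C2 and an epoxy–arene Friedel–Crafts closure inverts C4, which writes the 2,3-cis-3,4-trans array stereospecifically. All chirality descends from one catalytic epoxidation.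

Key step: step 11

Remark on the chemistry: the upper unit is numbered as a flavan (O1, C2, C3, C4, C4a to C8a; rings A, B, C). The target is read as (2R,3R,4S), that is 2,3-cis-3,4-trans. "Fl" stands for the 3,7,8-tris(benzyloxy)-2-[3,4-bis(benzyloxy)phenyl]-4-oxo-4H-chromen-5-yl group.

Step 1
Reactants: 1 gallacetophenone, 1-(2,3,4-trihydroxyphenyl)ethanone
Product: 2 1-[3,4-bis(benzyloxy)-2-hydroxyphenyl]ethanone
Conditions: BnBr (2.1 equiv), K2CO3, acetone, reflux
Reagents that add atoms: benzyl bromide, BrCc1ccccc1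
Why: Williamson etherification in which the 2-hydroxyl is tied up in a hydrogen bond to the acetyl carbonyl and stays free, so only O3 and O4 are benzylated.

Step 2
Reactants: 2 1-[3,4-bis(benzyloxy)-2-hydroxyphenyl]ethanone; 3 3,4-bis(benzyloxy)benzaldehyde
Product: 4 (E)-1-[3,4-bis(benzyloxy)-2-hydroxyphenyl]-3-[3,4-bis(benzyloxy)phenyl]prop-2-en-1-one
Conditions: KOH, EtOH/THF, rt; then aq. HCl
Reagents that add atoms: none
Why: Claisen–Schmidt condensation of the methyl ketone enolate with a non-enolisable aldehyde, where E1cB loss of water gives the conjugated (E)-chalcone.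

Step 3
Reactants: 4 the 2'-hydroxychalcone
Product: 5 7,8-bis(benzyloxy)-2-[3,4-bis(benzyloxy)phenyl]-3-hydroxy-4H-chromen-4-one
Conditions: 30% H2O2, NaOH, MeOH/THF, 0 °C to rt; then aq. HCl
Reagents that add atoms: hydrogen peroxide, OO
Why: Algar–Flynn–Oyamada reaction, in which alkaline peroxide oxidises the enone, the phenoxide cyclises and the product is oxidised on to the 3-hydroxyflavone, and the absence of a 6'-substituent disfavours the aurone pathway.

Step 4
Reactants: 5 the 3-hydroxyflavone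
Product: 6 3,7,8-tris(benzyloxy)-2-[3,4-bis(benzyloxy)phenyl]-4H-chromen-4-one (Fl–H)
Conditions: BnBr, K2CO3, DMF, 60 °C
Reagents that add atoms: benzyl bromide, BrCc1ccccc1
Why: Williamson etherification of the only remaining acidic hydroxyl, which removes a chelating and Mitsunobu-active site before the later steps.

Step 5
Reactants: 3 3,4-bis(benzyloxy)benzaldehyde
Product: 7 racemic 1-[3,4-bis(benzyloxy)phenyl]prop-2-en-1-ol
Conditions: vinylmagnesium bromide, THF, −78 to 0 °C; then H2O
Reagents that add atoms: vinylmagnesium bromide, C=C[Mg]Br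
Why: 1,2-addition of a Grignard reagent to an aromatic aldehyde, giving a racemic stereocentre that step 6 erases.

Step 6
Reactants: 7 racemic 1-[3,4-bis(benzyloxy)phenyl]prop-2-en-1-ol
Product: 8 1-[3,4-bis(benzyloxy)phenyl]prop-2-en-1-one
Conditions: MnO2, CH2Cl2, rt; used without storage
Reagents that add atoms: none
Why: Selective MnO2 oxidation of an alcohol that is both allylic and benzylic, under neutral conditions that spare the benzyl ethers and the polymerisable vinyl ketone.

Step 7
Reactants: 6 Fl–H; 8 1-[3,4-bis(benzyloxy)phenyl]prop-2-en-1-one (added slowly, excess)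
Product: 9 (E)-1-[3,4-bis(benzyloxy)phenyl]-3-Fl-prop-2-en-1-one
Conditions: [Cp*RhCl2]2 (5 mol %), AgSbF6 (20 mol %), Cu(OAc)2 (2.2 equiv), DCE, 100 °C
Reagents that add atoms: none
Why: Ketone-directed oxidative C–H olefination (Fujiwara–Moritani type), a known reaction of chromones and flavones, in which the C4 carbonyl oxygen guides cationic Cp*Rh (trivalent rhodium) into the peri C5–H bond through a five-membered rhodacycle, and alkene insertion with syn β-hydride elimination gives the (E)-enone while Cu(OAc)2 reoxidises the metal.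

Step 8
Reactants: 9 the (E)-enone
Product: 10 [3,4-bis(benzyloxy)phenyl][(2R,3S)-3-Fl-oxiran-2-yl]methanone (trans-oxirane)
Conditions: poly-L-leucine, urea–H2O2, DBU, THF, rt
Reagents that add atoms: urea–hydrogen peroxide, OO.NC(N)=O
Why: Juliá–Colonna epoxidation, in which the helical poly-L-leucine binds the peroxy enolate of the chalcone-type enone and should deliver the trans (αR,βS)-oxirane as it does with chalcones, setting C3 and C4 in one catalytic event, while the tetrasubstituted, donor-substituted C2=C3 bond of the flavonol is inert to nucleophilic peroxide.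

Step 9
Reactants: 10 the (2R,3S)-epoxy ketone
Product: 11 (S)-[3,4-bis(benzyloxy)phenyl][(2S,3S)-3-Fl-oxiran-2-yl]methanol (anti epoxy alcohol; the changed descriptor at oxirane C2 is only a priority effect)
Conditions: Zn(BH4)2 (ethereal solution), Et2O/THF, −20 °C; then H2O
Reagents that add atoms: none
Why: Chelation-controlled reduction of an α,β-epoxy ketone, in which zinc bridges the ketone and oxirane oxygens and hydride enters from the side of the C3 hydrogen, giving the anti (erythro) epoxy alcohol and setting C2 as (S), while the hindered vinylogous-ester carbonyl of the flavonol is left alone.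

Step 10
Reactants: 12 pyrogallol
Product: 13 2,2-diphenyl-1,3-benzodioxol-4-ol
Conditions: Ph2CCl2, neat, 170 °C
Reagents that add atoms: dichlorodiphenylmethane, ClC(Cl)(c1ccccc1)c1ccccc1
Why: Ketalisation of a catechol with a gem-dichloride, where any two neighbouring hydroxyls of the symmetric pyrogallol give the same ketal, leaving exactly one free phenol (the future O1) in a group that hydrogenolysis removes.

Step 11
Reactants: 11 the anti epoxy alcohol; 13 2,2-diphenyl-1,3-benzodioxol-4-ol
Product: 15 (2R,3R,4S)-2-[3,4-bis(benzyloxy)phenyl]-4-Fl-7,8-(diphenylmethylenedioxy)chroman-3-ol, via epoxy aryl ether 14 (not isolated)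
Conditions: n-Bu3P, TMAD (N,N,N',N'-tetramethylazodicarboxamide), toluene, 0 °C to rt; then HFIP added to the same flask (toluene/HFIP 1:3), rt to 40 °C
Reagents that add atoms: none
Why: n-Bu3P/TMAD turns the C2 hydroxyl of 11 into an alkoxyphosphonium ion that the phenoxide of 13 displaces by SN2 (Mitsunobu etherification, known for aryl oxiranyl carbinols), which makes O1–C2 and gives 14; HFIP then activates the oxirane by hydrogen bonding and the arene carbon ortho to O1 attacks C4 from the back (intramolecular Friedel–Crafts epoxy–arene cyclisation, the known route from aryl 3-arylglycidyl ethers to trans-4-arylchroman-3-ols), which makes C4a–C4. The only ring closed is pyran ring C, in a 6-endo-tet mode. C2 is controlled by SN2 inversion of the (S)-carbinol, C4 by inversion at the trans-oxirane carbon, and C3 keeps its C–O bond, so the anti, trans arrangement of 11 maps onto 2,3-cis-3,4-trans. In the chair-like transition state ring B sits equatorial while O3 and Fl are axial and anti, so even a more cationic opening should converge on the same 3,4-trans product. Three selectivities are needed: O- rather than C-alkylation at C2 (secured by the non-ionising first stage in toluene), 6-endo rather than 5-exo opening (C4 is benzylic and para to O8 of the flavonol ring A, C3 is not activated), and attack by the right arene carbon (the tether reaches only C4a, which is also para to the ketal oxygen O7).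

Step 12
Reactants: 15 the protected biflavonoid
Product: 16 target, 5-[(2R,3R,4S)-2-(3,4-dihydroxyphenyl)-3,7,8-trihydroxychroman-4-yl]-2-(3,4-dihydroxyphenyl)-3,7,8-trihydroxy-4H-chromen-4-one
Conditions: H2 (1 atm), Pd(OH)2/C, THF/MeOH, rt
Reagents that add atoms: none
Why: Global hydrogenolysis of seven benzyl ethers and the diphenylmethylene ketal over palladium, under conditions where the flavan C2–O1 bond, the C4–aryl bonds and the flavonol enone normally persist, so no stereocentre is touched.

Compound list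
1 | gallacetophenone | CC(=O)c1ccc(O)c(O)c1O | starting material
2 | 1-[3,4-bis(benzyloxy)-2-hydroxyphenyl]ethanone | CC(=O)c1ccc(OCc2ccccc2)c(OCc2ccccc2)c1O | intermediate
3 | 3,4-bis(benzyloxy)benzaldehyde | O=Cc1ccc(OCc2ccccc2)c(OCc2ccccc2)c1 | starting material
4 | (E)-2'-hydroxy-3,4,3',4'-tetrakis(benzyloxy)chalcone | O=C(/C=C/c1ccc(OCc2ccccc2)c(OCc2ccccc2)c1)c1ccc(OCc2ccccc2)c(OCc2ccccc2)c1O | intermediate
5 | 7,8-bis(benzyloxy)-2-[3,4-bis(benzyloxy)phenyl]-3-hydroxy-4H-chromen-4-one | O=c1c(O)c(-c2ccc(OCc3ccccc3)c(OCc3ccccc3)c2)oc2c(OCc3ccccc3)c(OCc3ccccc3)ccc12 | intermediate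
6 | 3,7,8-tris(benzyloxy)-2-[3,4-bis(benzyloxy)phenyl]-4H-chromen-4-one (Fl–H) | O=c1c(OCc3ccccc3)c(-c2ccc(OCc3ccccc3)c(OCc3ccccc3)c2)oc2c(OCc3ccccc3)c(OCc3ccccc3)ccc12 | intermediate
7 | racemic 1-[3,4-bis(benzyloxy)phenyl]prop-2-en-1-ol | C=CC(O)c1ccc(OCc2ccccc2)c(OCc2ccccc2)c1 | intermediate
8 | 1-[3,4-bis(benzyloxy)phenyl]prop-2-en-1-one | C=CC(=O)c1ccc(OCc2ccccc2)c(OCc2ccccc2)c1 | intermediate
9 | (E)-1-[3,4-bis(benzyloxy)phenyl]-3-Fl-prop-2-en-1-one | O=C(/C=C/c1cc(OCc2ccccc2)c(OCc2ccccc2)c2oc(-c3ccc(OCc4ccccc4)c(OCc4ccccc4)c3)c(OCc3ccccc3)c(=O)c12)c1ccc(OCc2ccccc2)c(OCc2ccccc2)c1 | intermediate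
10 | [3,4-bis(benzyloxy)phenyl][(2R,3S)-3-Fl-oxiran-2-yl]methanone | O=C(c1ccc(OCc2ccccc2)c(OCc2ccccc2)c1)[C@@H]5O[C@H]5c1cc(OCc2ccccc2)c(OCc2ccccc2)c2oc(-c3ccc(OCc4ccccc4)c(OCc4ccccc4)c3)c(OCc3ccccc3)c(=O)c12 | intermediate
11 | (S)-[3,4-bis(benzyloxy)phenyl][(2S,3S)-3-Fl-oxiran-2-yl]methanol | O[C@@H](c1ccc(OCc2ccccc2)c(OCc2ccccc2)c1)[C@@H]5O[C@H]5c1cc(OCc2ccccc2)c(OCc2ccccc2)c2oc(-c3ccc(OCc4ccccc4)c(OCc4ccccc4)c3)c(OCc3ccccc3)c(=O)c12 | intermediate
12 | pyrogallol | Oc1cccc(O)c1O | starting material
13 | 2,2-diphenyl-1,3-benzodioxol-4-ol | Oc1cccc2OC(c3ccccc3)(c3ccccc3)Oc12 | intermediate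
14 | 4-{(R)-[3,4-bis(benzyloxy)phenyl][(2R,3S)-3-Fl-oxiran-2-yl]methoxy}-2,2-diphenyl-1,3-benzodioxole | c1ccc2OC(c3ccccc3)(c3ccccc3)Oc2c1O[C@H](c1ccc(OCc2ccccc2)c(OCc2ccccc2)c1)[C@@H]5O[C@H]5c1cc(OCc2ccccc2)c(OCc2ccccc2)c2oc(-c3ccc(OCc4ccccc4)c(OCc4ccccc4)c3)c(OCc3ccccc3)c(=O)c12 | intermediate
15 | (2R,3R,4S)-2-[3,4-bis(benzyloxy)phenyl]-4-Fl-7,8-(diphenylmethylenedioxy)chroman-3-ol | O=c1c(OCc7ccccc7)c(-c2ccc(OCc7ccccc7)c(OCc7ccccc7)c2)oc2c(OCc7ccccc7)c(OCc7ccccc7)cc([C@H]3c4ccc5OC(c6ccccc6)(c6ccccc6)Oc5c4O[C@H](c4ccc(OCc7ccccc7)c(OCc7ccccc7)c4)[C@@H]3O)c12 | intermediate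
16 | CNP0395591.1 | O=c1c(O)c(-c2ccc(O)c(O)c2)oc2c(O)c(O)cc([C@H]3c4ccc(O)c(O)c4O[C@H](c4ccc(O)c(O)c4)[C@@H]3O)c12 | target

Total steps: 12. Longest linear sequence: 9 steps (1, 2, 3, 4, 7, 8, 9, 11, 12).

Steps most likely to fail

Step 11. The alkoxyphosphonium ion sits on an electron-rich benzylic carbon and may ionise in part, which would erode the inversion at C2. In HFIP the oxirane may also rearrange by a hydride shift before the arene reaches C4.
- The fallback sets out from 10 and 12, comes back at 16, and makes the two bonds in separate steps with the C–C bond first.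
- BF3·OEt2 in Et2O/CH2Cl2 at low temperature opens the oxirane of 10 at C4 with free pyrogallol. Its two reactive carbons are equivalent, each ortho to one hydroxyl and para to another. This should give, with inversion, the (2R,3S)-α-hydroxy ketone F4.
- Chelation-controlled reduction with Zn(BH4)2 gives the (1S,2R,3S)-anti diol F5.
- An intramolecular Mitsunobu reaction (PPh3, DIAD, THF) closes O1–C2 with inversion. Only the hydroxyl ortho to C4a can form a six-membered ring. The product is the hepta-O-benzyl flavan-3-ol with a free 7,8-catechol F6.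
- Hydrogenolysis as in step 12 leads to 16.

Step 7. The rhodium enolate formed after insertion may be protonated instead of undergoing β-hydride elimination. The ketone of 8 may direct olefination of its own aryl ring, and 8 may polymerise at the reaction temperature.
- The fallback sets out from 6 and comes back at 9.
- The same peri C–H bond is olefinated with N-methoxy-N-methylacrylamide, a well-behaved partner that has no aryl C–H bond of its own, to give the Weinreb enamide F1.
- The B-ring is then brought in as a nucleophile. [3,4-Bis(benzyloxy)phenyl]magnesium bromide F2, made from commercial 4-bromo-1,2-bis(benzyloxy)benzene and Mg, is added in THF at −40 °C.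
- The chelated tetrahedral adduct collapses to 9 only on work-up. Steps 5 and 6 then fall away.

Step 8. The bulky β-aryl group with its peri carbonyl may fit the polyleucine helix badly, which would mean slow turnover and poor facial selectivity.
- The fallback sets out from 9, comes back at 11, and replaces steps 8 and 9.
- Luche reduction (NaBH4, CeCl3·7H2O, MeOH/THF) gives the racemic (E)-allylic alcohol F3.
- A Sharpless kinetic-resolution epoxidation (Ti(OiPr)4, L-(+)-DIPT, t-BuOOH, 4 Å MS, CH2Cl2, −20 °C) should convert the faster (R)-enantiomer into the anti epoxy alcohol 11.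
- The unreacted (S)-alcohol is returned to 9 with MnO2.

Further compounds
F1 | step 7 | (E)-N-methoxy-N-methyl-3-Fl-prop-2-enamide | CON(C)C(=O)/C=C/c1cc(OCc2ccccc2)c(OCc2ccccc2)c2oc(-c3ccc(OCc4ccccc4)c(OCc4ccccc4)c3)c(OCc3ccccc3)c(=O)c12
F2 | step 7 | [3,4-bis(benzyloxy)phenyl]magnesium bromide | Br[Mg]c1ccc(OCc2ccccc2)c(OCc2ccccc2)c1
F3 | step 8 | racemic (E)-1-[3,4-bis(benzyloxy)phenyl]-3-Fl-prop-2-en-1-ol | OC(/C=C/c1cc(OCc2ccccc2)c(OCc2ccccc2)c2oc(-c3ccc(OCc4ccccc4)c(OCc4ccccc4)c3)c(OCc3ccccc3)c(=O)c12)c1ccc(OCc2ccccc2)c(OCc2ccccc2)c1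
F4 | step 11 | (2R,3S)-1-[3,4-bis(benzyloxy)phenyl]-3-Fl-2-hydroxy-3-(2,3,4-trihydroxyphenyl)propan-1-one | O=C(c1ccc(OCc2ccccc2)c(OCc2ccccc2)c1)[C@H](O)[C@@H](c1cc(OCc2ccccc2)c(OCc2ccccc2)c2oc(-c3ccc(OCc4ccccc4)c(OCc4ccccc4)c3)c(OCc3ccccc3)c(=O)c12)c1ccc(O)c(O)c1O
F5 | step 11 | (1S,2R,3S)-1-[3,4-bis(benzyloxy)phenyl]-3-Fl-3-(2,3,4-trihydroxyphenyl)propane-1,2-diol | O[C@@H](c1ccc(OCc2ccccc2)c(OCc2ccccc2)c1)[C@H](O)[C@@H](c1cc(OCc2ccccc2)c(OCc2ccccc2)c2oc(-c3ccc(OCc4ccccc4)c(OCc4ccccc4)c3)c(OCc3ccccc3)c(=O)c12)c1ccc(O)c(O)c1O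
F6 | step 11 | (2R,3R,4S)-2-[3,4-bis(benzyloxy)phenyl]-4-Fl-chroman-3,7,8-triol | O=c1c(OCc7ccccc7)c(-c2ccc(OCc7ccccc7)c(OCc7ccccc7)c2)oc2c(OCc7ccccc7)c(OCc7ccccc7)cc([C@H]3c4ccc(O)c(O)c4O[C@H](c4ccc(OCc7ccccc7)c(OCc7ccccc7)c4)[C@@H]3O)c12
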